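Atom labels: C1 = oxirane carbon bearing Br, C2 = oxirane carbon bearing the side chain, C3 = the exocyclic CBr2 carbon that carries the butyl group.
Cuts: (a) the O–C1 bond of the oxirane, back to a C2 alkoxide beside a C1 CHBr2 group; (b) the two C1–Br bonds, back to a C1 aldehyde, itself the stump of a terminal dioxolane; (c) the C2–C3 bond, back to an aldehyde carbon (C2) and a dibromo carbanion (C3).
Enabling feature: the fully halogenated C3 is bonded directly to the oxygen-bearing ring carbon C2, and the lone C–H of a 1,1-dibromoalkane is acidic enough for a lithium amide. C3 can therefore arrive as a lithium carbenoid with both bromines in place, and C2 as a carbonyl carbon.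
Forward: the chain is joined first (C2–C3), the C2 hydroxyl is silylated, the dioxolane is cut down to the C1 aldehyde, CHO becomes CHBr2, and the only ring, the oxirane, closes last.
Stereochemistry: C2 (S) comes from Felkin–Anh addition under the control of the dioxolane stereocentre of (S)-glyceraldehyde acetonide, which is then excised. C1 (R) is induced by C2 in the trans-selective ring closure.

Key step: step 3

Assumption: the α-bromo oxirane is taken to be isolable, because its rearrangement to an α-bromo aldehyde would need a cation at C2, which the neighbouring CBr2 group destabilises. It is still handled cold and kept from acids, Lewis acids and nucleophiles.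

Step 1
Reactants: 1 pentanal
Product: 2 1,1-dibromopentane
Conditions: P(OPh)3, Br2, CH2Cl2, −78 °C; then 1, −78 °C → rt; distil
Reagents that add atoms: bromine, BrBr
Why: This is a deoxygenative gem-dibromination of an aldehyde with the bromophosphonium reagent from P(OPh)3 and Br2, in which the carbonyl oxygen leaves as triphenyl phosphate and both bromides end on the former carbonyl carbon, a routine reaction for unbranched aliphatic aldehydes that creates no stereocentre.

Step 2
Reactants: 3 (R)-(2,2-dimethyl-1,3-dioxolan-4-yl)methanol [(R)-solketal]
Product: 4 (S)-2,2-dimethyl-1,3-dioxolane-4-carbaldehyde [(S)-glyceraldehyde acetonide]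
Conditions: IBX, EtOAc, 80 °C; filter, concentrate, distil just before use
Reagents that add atoms: none
Why: The hypervalent-iodine (IBX) oxidation of a primary alcohol stops at the aldehyde under neutral, non-aqueous conditions, so no bond to the stereocentre is touched and it is not enolised, and the descriptor changes from R to S only because CHO outranks the ring CH2O.

Step 3
Reactants: 2 1,1-dibromopentane; 4 (S)-2,2-dimethyl-1,3-dioxolane-4-carbaldehyde
Product: 7 (S)-2,2-dibromo-1-[(S)-2,2-dimethyl-1,3-dioxolan-4-yl]hexan-1-ol, via 1,1-dibromopentyllithium 5 (not isolated), via lithium alkoxide 6 (not isolated)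
Conditions: 2 added to LiN(iPr)2 (LDA), THF–Et2O–pentane (4:1:1), −100 °C; then 4, −100 °C; AcOH/THF quench at −100 °C; chromatography
Reagents that add atoms: none
Why: LiN(iPr)2 removes the hydrogen between the two bromines of 2 at about −100 °C, where carbenoid 5 lives long enough to be used, and 5 attacks the carbonyl carbon of 4 to give alkoxide 6, which is protonated while still cold. The reaction type is the known 1,2-addition of 1,1-dihaloalkyllithium carbenoids to aldehydes; it forms one C–C bond (C2–C3) and no ring. The new C2 stereocentre is controlled by the dioxolane stereocentre: in the Felkin–Anh (polar) transition state the ring C–O bond stands perpendicular to the carbonyl group and the bulky, non-chelated nucleophile enters opposite to it, past the hydrogen, which should give the anti (S,S) carbinol. The step needs diastereofacial selectivity, secured by the α-oxygen stereocentre together with the size of 5, and it needs addition to win over enolisation of 4 and α-elimination of 5, secured by the very low temperature and by pre-forming the carbenoid. The acid quench before any warming prevents 6 from displacing a C3 bromide, and the minor syn carbinol can be removed by chromatography.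

Step 4
Reactants: 7 (S)-2,2-dibromo-1-[(S)-2,2-dimethyl-1,3-dioxolan-4-yl]hexan-1-ol
Product: 8 tert-butyl{(S)-2,2-dibromo-1-[(S)-2,2-dimethyl-1,3-dioxolan-4-yl]hexyloxy}dimethylsilane
Conditions: TBSOTf, 2,6-lutidine, CH2Cl2, −78 → 0 °C
Reagents that add atoms: tert-butyldimethylsilyl triflate (TBSOTf), CC(C)(C)[Si](C)(C)OS(=O)(=O)C(F)(F)F
Why: Silyl triflate silylation with a hindered pyridine base works on crowded secondary alcohols and never generates a free alkoxide, so no C3 bromide is displaced and both stereocentres stay untouched.

Step 5
Reactants: 8 tert-butyl{(S)-2,2-dibromo-1-[(S)-2,2-dimethyl-1,3-dioxolan-4-yl]hexyloxy}dimethylsilane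
Product: 10 (S)-3,3-dibromo-2-(tert-butyldimethylsilyloxy)heptanal, via silyloxy diol 9 (not isolated)
Conditions: H5IO6, EtOAc, 0 °C → rt; short silica plug, used at once
Reagents that add atoms: none
Why: Periodic acid in ethyl acetate hydrolyses the terminal isopropylidene acetal and then carries out the Malaprade glycol cleavage of the liberated 1,2-diol in the same flask, turning the relay stereocentre into the C1 aldehyde carbon in a base-free medium, so C2 is not epimerised, no HBr is lost and the hindered TBS ether should tolerate the brief acid exposure.

Step 6
Reactants: 10 (S)-3,3-dibromo-2-(tert-butyldimethylsilyloxy)heptanal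
Product: 11 (S)-tert-butyldimethyl[(1,1,3,3-tetrabromoheptan-2-yl)oxy]silane
Conditions: P(OPh)3, Br2, CH2Cl2, −78 °C; then 10, −78 °C → rt
Reagents that add atoms: bromine, BrBr
Why: The same deoxygenative gem-dibromination as in step 1 binds the aldehyde oxygen to phosphorus and delivers two bromides to C1 without any added base, so the acidic C2–H is not removed and C2 keeps its S configuration.

Step 7
Reactants: 11 (S)-tert-butyldimethyl[(1,1,3,3-tetrabromoheptan-2-yl)oxy]silane
Product: 13 (2R,3S)-2-bromo-3-(1,1-dibromopentyl)oxirane, via tetrabromo alkoxide 12 (not isolated)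
Conditions: TBAF (1.0 equiv), THF, −78 → 0 °C; pentane extraction, Florisil, cold
Reagents that add atoms: none
Why: Fluoride cleaves the Si–O bond and alkoxide 12 displaces one of the two diastereotopic C1 bromides in a 3-exo-tet halohydrin-type closure (the known collapse of β,β-dihalo alkoxides to α-halo oxiranes), in which C2 is untouched, the transition state holding the remaining C1 bromine away from the CBr2Bu group sets C1 as R (trans), and closure at the open CHBr2 carbon is expected to outrun attack at the fully substituted C3, which would force CHBr2 cis to Br or butyl.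

Compound list
1 | pentanal | CCCCC=O | starting material
2 | 1,1-dibromopentane | CCCCC(Br)Br | intermediate
3 | (R)-(2,2-dimethyl-1,3-dioxolan-4-yl)methanol | OC[C@@H]1COC(C)(C)O1 | starting material
4 | (S)-2,2-dimethyl-1,3-dioxolane-4-carbaldehyde | O=C[C@@H]1COC(C)(C)O1 | intermediate
5 | 1,1-dibromopentyllithium | [Li]C(Br)(Br)CCCC | intermediate
6 | lithium (S)-2,2-dibromo-1-[(S)-2,2-dimethyl-1,3-dioxolan-4-yl]hexan-1-olate | [Li+].CCCCC(Br)(Br)[C@@H]([O-])[C@@H]1COC(C)(C)O1 | intermediate
7 | (S)-2,2-dibromo-1-[(S)-2,2-dimethyl-1,3-dioxolan-4-yl]hexan-1-ol | CCCCC(Br)(Br)[C@@H](O)[C@@H]1COC(C)(C)O1 | intermediate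
8 | tert-butyl{(S)-2,2-dibromo-1-[(S)-2,2-dimethyl-1,3-dioxolan-4-yl]hexyloxy}dimethylsilane | CCCCC(Br)(Br)[C@@H](O[Si](C)(C)C(C)(C)C)[C@@H]1COC(C)(C)O1 | intermediate
9 | (2S,3S)-4,4-dibromo-3-(tert-butyldimethylsilyloxy)octane-1,2-diol | CCCCC(Br)(Br)[C@@H](O[Si](C)(C)C(C)(C)C)[C@@H](O)CO | intermediate
10 | (S)-3,3-dibromo-2-(tert-butyldimethylsilyloxy)heptanal | CCCCC(Br)(Br)[C@@H](O[Si](C)(C)C(C)(C)C)C=O | intermediate
11 | (S)-tert-butyldimethyl[(1,1,3,3-tetrabromoheptan-2-yl)oxy]silane | CCCCC(Br)(Br)[C@@H](O[Si](C)(C)C(C)(C)C)C(Br)Br | intermediate
12 | tetrabutylammonium (S)-1,1,3,3-tetrabromoheptan-2-olate | CCCCC(Br)(Br)[C@@H]([O-])C(Br)Br.CCCC[N+](CCCC)(CCCC)CCCC | intermediate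
13 | (2R,3S)-2-bromo-3-(1,1-dibromopentyl)oxirane | CCCCC(Br)(Br)[C@H]1O[C@@H]1Br | target

Total step count: 7. Longest linear sequence: 6 (steps 2–7, or step 1 followed by steps 3–7).

Steps most likely to fail

Step 7. What may go wrong:
- The alkoxide may close onto C3 instead of C1.
- The basic fluoride may strip HBr along C3–C4.
- Soluble fluoride or bromide may open the product.

The fallback separates deprotection from ring closure and runs the closure as a discrete halohydrin cyclisation without any soluble nucleophile. It sets out from 11. HF·pyridine in THF at 0 °C removes the silyl group under acidic conditions and should give the neutral, purifiable halohydrin (S)-1,1,3,3-tetrabromoheptan-2-ol F1. F1 is then deprotonated with NaH in THF at −20 → 0 °C, where NaBr precipitates as the ring forms. The fallback rejoins the route at 13.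

Step 6. What may go wrong:
- Displacement at the crowded, electron-poor C1 may be sluggish.
- The bromophosphonium reagent may attack the silyl ether.
- The aldehyde may lose HBr or epimerise at C2 while it waits to react.

The fallback replaces oxygen activation by an oxidative nitrogen-extrusion route. It sets out from 10. Condensation with 1,2-bis(tert-butyldimethylsilyl)hydrazine (cat. Sc(OTf)3, CH2Cl2, rt) should give (E)-1-(tert-butyldimethylsilyl)-2-[(S)-3,3-dibromo-2-(tert-butyldimethylsilyloxy)heptylidene]hydrazine F2, in which the C2–H is far less acidic than in the aldehyde. Oxidative bromination of F2 with CuBr2 and Et3N in MeOH, with loss of nitrogen, places both bromines on C1. The fallback rejoins the route at 11.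

Step 3. What may go wrong:
- The carbenoid may undergo α-elimination before it is trapped.
- Facial selectivity at the aldehyde may be only modest, so that much material carries the wrong configuration at C2.

The fallback keeps the carbenoid addition for the C2–C3 bond but moves the stereochemical decision to a reagent-controlled hydride delivery. It sets out from 7 taken as the unseparated carbinol mixture. Dess–Martin periodinane with NaHCO3 in CH2Cl2 converges both epimers on 2,2-dibromo-1-[(S)-2,2-dimethyl-1,3-dioxolan-4-yl]hexan-1-one F3. Corey–Bakshi–Shibata reduction follows, with (R)-1-methyl-3,3-diphenyltetrahydro-1H,3H-pyrrolo[1,2-c][1,3,2]oxazaborole and catecholborane in toluene at −78 °C. In this reduction CBr2Bu takes the role of the large group, as trihalomethyl groups do, so it should return the (S)-carbinol. The fallback rejoins the route at 7.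

Further compounds
F1 | step 7 | (S)-1,1,3,3-tetrabromoheptan-2-ol | CCCCC(Br)(Br)[C@@H](O)C(Br)Br
F2 | step 6 | (E)-1-(tert-butyldimethylsilyl)-2-[(S)-3,3-dibromo-2-(tert-butyldimethylsilyloxy)heptylidene]hydrazine | CCCCC(Br)(Br)[C@@H](O[Si](C)(C)C(C)(C)C)/C=N/N[Si](C)(C)C(C)(C)C
F3 | step 3 | 2,2-dibromo-1-[(S)-2,2-dimethyl-1,3-dioxolan-4-yl]hexan-1-one | CCCCC(Br)(Br)C(=O)[C@@H]1COC(C)(C)O1
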